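Atom numbering used throughout: five-membered ring C1(CH3)–C2–C3–C4(OH)(i-Pr)–C5; seven-membered ring C5–C6(O-acyl)–C7–C8(CH3)–C9–C10–C1; epoxide oxygen on C8 and C9. "Methyl face" means the face of the bicycle that carries the C1 methyl group, "H5 face" the opposite one.

## The problem

Compound 16 is a daucane-type sesquiterpenoid ester in which a cyclopentane (C1–C5) is trans-fused along C1–C5 to a cycloheptane (C5–C10 and C1) that carries a 3,4-dimethoxybenzoate at C6 and a trisubstituted epoxide across C8–C9. Six stereocentres have to be set: quaternary C1 (R), the tertiary isopropyl carbinol C4 (R), the ring-fusion methine C5 (S), the acyloxy carbon C6 (S) and the epoxide carbons C8 (R) and C9 (S). The C4 hydroxyl lies on the methyl face, whereas the isopropyl group, the C6 oxygen and the epoxide oxygen lie on the H5 face. C1 has no neighbouring stereocentre or heteroatom to derive it from, so it must be created by a chiral catalyst and then act as the anchor: C5 by a facial choice next to C1, C6 by the geometry of the C5–C6 bond formation, C4 by addition to a ketone of the rigid bicycle, and C8/C9 by delivery from the C6 hydroxyl. The weakest link is C1 to C5, because C1 tells the two faces of C5 apart only through a methyl group against a CH2 arm. Several groups are fragile: the epoxide is acid-labile and can be opened transannularly by the C4 hydroxyl, the tertiary alcohol dehydrates, the ester does not survive organometallic reagents, and on the way a β-hydroxy ketone (retro-aldol, epimerisation at C5) and β,γ-unsaturated carbonyl compounds (double-bond migration into conjugation) must be handled. The enabling feature is that C1, C5 and C4 are the β-carbon, α-carbon and carbonyl carbon of a cyclopentanone, while C6 is a carbinol carbon bonded to C5; the five-membered ring with C6 is therefore the aldol of a β-methylated cyclopentanone. The rest of the seven-membered ring reduces to two olefin-terminated arms, C10–C9 on C1 and C7–C8 on C6, whose union gives the C8=C9 alkene that is homoallylic to the C6 hydroxyl and becomes the epoxide.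

## Retrosynthesis

**Ester.** The C6 O–acyl bond of 16 is cut first, giving epoxy diol 14 and commercial 3,4-dimethoxybenzoyl chloride 15. This removes the one group that no organometallic or fluoride step would tolerate, and it frees the C6 hydroxyl, which is needed one step earlier as a directing group. Cutting the epoxide first would give up that direction. The forward reaction must acylate a secondary alcohol beside a tertiary one and an epoxide, so it has to run under base only.

**Epoxide.** Both C–O bonds of the epoxide in 14 are removed to give the ene diol 13. An epoxide cannot be carried through Grignard addition or metathesis, whereas the alkene is the natural product of ring closure. Compound 13 has four stereocentres instead of six. The forward step must put oxygen on the H5 face; the homoallylic C6 hydroxyl on that face and the axial C1 methyl on the other both favour this.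

**Isopropyl group.** After masking the C6 hydroxyl as its triethylsilyl ether (12), the C4–CH(CH3)2 bond is cut to give the bicyclic ketone 11. This restores the carbonyl that the key step needs. The addition is placed on the bicycle and not on the monocyclic ketone 10, because the trans-fused skeleton holds the C1 methyl axial over one face of the C4 carbonyl. Compound 11 has three stereocentres. The forward step must add a branched nucleophile to a hindered, enolisable ketone from the H5 face without epimerising C5.

**Seven-membered ring.** The C8=C9 bond of 11 is cut by retro-metathesis to give the monocyclic diene 10. Closing C9–C10 or C7–C8 by alkylation or cross-coupling would need extra functional groups at both ends. The two alkenes, in contrast, arrive free of charge with the building blocks of the key step, and the double bond lands where the epoxide is needed. The forward step must form a trisubstituted cycloheptene trans-fused to a cyclopentanone; the hydroxyl is silylated beforehand (9 to 10) so that no retro-aldol can occur on warming.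

**Five-membered ring, key disconnection.** In 9 the C1–CH3 bond and the C5–C6 bond are cut together, giving 3-allylcyclopent-2-en-1-one 4, trimethylaluminium 7 and 3-methylbut-3-enal 6.
- Cutting only C5–C6 would require a preformed 3-allyl-3-methylcyclopentanone to enolise toward its hindered α-carbon, which it would not do. Conjugate addition generates the enolate at C5 and nowhere else, and sets C1 in the same operation.
- Cutting C1–C10 instead (allyl transfer to 3-methylcyclopentenone) would rest on a conjugate allyl transfer, which is far less dependable than the methyl transfer from Me3Al.
- Three achiral pieces replace a compound with three stereocentres. The configurations of 9 were checked atom by atom against 16 (C1 R, C5 S, C6 S).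
- The forward reaction must deliver methyl enantioselectively, bring the aldehyde onto the enolate face anti to the allyl arm through a closed transition state, and do so before the labile aldehyde isomerises.

**Building blocks.** Enone 4 is cut at the bond between the ring and the allyl group, with carbonyl transposition, to 3-ethoxycyclopent-2-en-1-one 1 and allylmagnesium bromide 2. Aldehyde 6 is one oxidation level above 3-methylbut-3-en-1-ol 5.

## Roads not taken

**Alternative 1:** The cut is C9–C10. The precursor is the monocyclic diiodide A1, a cyclopentane with a neopentyl CH2I on C1, the C4 carbinol as a trimethylsilyl ether, and a C5 side chain ending in a (Z)-vinyl iodide. Forward, Zn inserts into the C10–I bond and Pd(P(t-Bu)3)2 couples the alkylzinc with the vinyl iodide, closing the seven-membered ring to the bicyclic bis-silyl ether A2.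
- Merits: the C10 organometallic has no β-hydrogen to lose, the alkene position and geometry are fixed by the vinyl iodide, and the tertiary carbinol is already in place when the ring closes.
- Weak points: selective zinc insertion into a hindered neopentyl iodide beside a vinyl iodide is delicate; seven-membered ring closure by alkyl–alkenyl coupling is entropically poor and must compete with intermolecular coupling; and A1 needs all of C1, C4, C5 and C6 plus two different iodides to be installed on a monocycle, where the C4 addition has less facial bias.
- Comparison: this road is more robust in one respect, since the hindered ketone addition is not performed next to a finished seven-membered ring. Against it the chosen plan sets a much shorter sequence and two alkenes that come with the key step instead of two iodides that must be made separately. It also leaves the C1/C5/C6 problem unsolved, which still has to be answered before A1 exists.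

**Alternative 2:** The cuts are C1–C10 and a temporary C5–C9 bond. The precursor is the 2-(pent-4-enyl)-substituted 3-methylcyclopentenone A3, whose tether carries the C6 silyl ether and a C8 methyl ether. Irradiation at 350 nm gives the tricyclic photoadduct A4 (cyclopentanone, cyclobutane, cyclopentane). Reductive cleavage of the C5–C9 bond with SmI2, with loss of methoxide from C8, then opens the seven-membered ring and leaves the C8=C9 alkene and the C4 enolate.
- Merits: quaternary C1 is formed intramolecularly with dependable regiochemistry (three-atom tether), no chiral catalyst is needed, and the methyl-versus-allyl discrimination that burdens the chosen plan does not arise.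
- Weak points: absolute configuration must first be put into C6 by a separate asymmetric step; facial selectivity of the cycloaddition hangs on one silyloxy stereocentre of a flexible tether; the C8 ether centre must be built only to be destroyed; and C5 is set last, by protonation of the enolate released in the fragmentation, where cis or trans ring fusion is not secured.
- Comparison: this road is better at fixing C1 relative to C6. The chosen plan sets against it catalytic enantiocontrol, C5 and C6 formed in the same closed transition state, and fewer steps.

**Alternative 3:** The cut is C3–C4. The precursor is the α-branched aldehyde A5 with two vinyl groups and a methyl group on C1 and with C5 and C6 already set. [Rh(BINAP)]ClO4 of the appropriate handedness adds the aldehyde C–H bond across one vinyl group and closes the cyclopentanone A6, a 3-methyl-3-vinylcyclopentanone with the silyloxy ketal side chain.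
- Merits: C5 and C6 can be made beforehand by an acyclic aldol of high reliability, and C1 is then set relative to C5 by a catalyst choosing between two vinyl groups. This is better than the chosen plan exactly at its weak point.
- Weak points: A5, with a divinyl quaternary carbon next to a stereocentre, is laborious; α-branched pentenals react slowly and decarbonylate; and the catalyst may have to override the substrate's own bias. The surviving vinyl group supplies C10 and C9 but cannot be closed onto C8 by metathesis, which would give a six-membered ring. Hydroboration, oxidation and a carbonyl coupling to the C8 ketone would be needed while the C4 ketone is present.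
- Comparison: the chosen plan sets against the catalyst-controlled C1/C5 relationship its convergence (two bonds and three stereocentres from three small achiral pieces in one flask) and a direct metathesis closure.

Key step: step 3

Assumption: the phosphoramidite L* written in step 3, O,O'-(biphenyl-2,2'-diyl) N,N-bis[(S)-1-(naphthalen-2-yl)ethyl]phosphoramidite, is taken to deliver methyl to the Si face of the β-carbon of 4 (giving R at C1); if its sense of induction is the opposite, the mirror-image ligand is used and nothing else changes.

## Route

Step 1
Reactants: 1 3-ethoxycyclopent-2-en-1-one; 2 allylmagnesium bromide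
Product: 4 3-allylcyclopent-2-en-1-one, via tertiary magnesium alkoxide 3 (not isolated)
Conditions: 2 (1.2 equiv), Et2O, 0 °C; then 1 M HCl, 0 °C, short contact
Reagents that add atoms: water, O
Why: Stork–Danheiser sequence: 1,2-addition of the Grignard reagent to the vinylogous ester, then acid-induced ionisation of the tertiary allylic alcohol and hydrolysis of the enol ether transpose the carbonyl. Cold, dilute acid and short contact should keep the allyl double bond from moving into conjugation; no stereocentre is formed.

Step 2
Reactants: 5 3-methylbut-3-en-1-ol
Product: 6 3-methylbut-3-enal
Conditions: Dess–Martin periodinane (1.2 equiv), pyridine (2 equiv), CH2Cl2, 0 °C to rt; Na2S2O3/NaHCO3 wash; used at once as a dried solution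
Reagents that add atoms: none
Why: Dess–Martin oxidation of a primary homoallylic alcohol under buffered, near-neutral conditions, which should leave the 1,1-disubstituted alkene out of conjugation. The aldehyde is volatile and labile and is therefore not stored.

Step 3
Reactants: 4 3-allylcyclopent-2-en-1-one; 7 trimethylaluminium; 6 3-methylbut-3-enal
Product: 9 (2S,3R)-3-allyl-2-[(1S)-1-hydroxy-3-methylbut-3-en-1-yl]-3-methylcyclopentan-1-one, via dimethylaluminium enolate 8 (not isolated)
Conditions: 7 (1.2 equiv), CuTC [Cu(O2C-C4H3S), copper thiophene-2-carboxylate] (5 mol %), phosphoramidite L* (10 mol %), Et2O, −30 to −10 °C; then 6 (2 equiv), −78 °C; aq. KNaC4H4O6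
Reagents that add atoms: none
Why: CuTC and the phosphoramidite form with Me3Al a chiral methylcopper–aluminium species that binds the enone while aluminium activates the carbonyl; oxidative addition at the β-carbon and reductive elimination from a transient trivalent copper intermediate form C1–CH3 and leave the dimethylaluminium enolate 8. The closest known reaction type is the copper-catalysed asymmetric conjugate addition of trialkylaluminium reagents to 3-substituted cyclopentenones with aldol trapping of the aluminium enolate, a three-component conjugate addition–aldol coupling; no ring is closed. C1 (R) is set by the ligand, which delivers methyl to the Si face of the β-carbon. C6 (S) follows from a Zimmerman–Traxler chair in which aluminium bridges the enolate and aldehyde oxygens: the ring enolate can only be E and the methallyl group of 6 sits equatorial, which gives the anti aldol. C5 (S) is set by the face of 8 that the aldehyde takes, the one anti to the allyl arm and syn to the smaller methyl group at C1; running the aldol at −78 °C on the neutral, tightly bound aluminium enolate (no ate complex) should make the most of this small difference, and the C5 epimer is a diastereomer to be removed by chromatography. Chemoselectivity (1,4- over 1,2-methyl transfer; aldol ahead of methylation of 6 by residual Me3Al or isomerisation of 6 to the conjugated enal) rests on copper catalysis, the low temperature, the absence of any alkyllithium and the excess of 6. Enolate regiochemistry is not in question, because conjugate addition generates the enolate only between C4 and C5.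

Step 4
Reactants: 9 (2S,3R)-3-allyl-2-[(1S)-1-hydroxy-3-methylbut-3-en-1-yl]-3-methylcyclopentan-1-one
Product: 10 (2S,3R)-3-allyl-3-methyl-2-[(1S)-3-methyl-1-(triethylsilyloxy)but-3-en-1-yl]cyclopentan-1-one
Conditions: Et3SiOTf (1.2 equiv), 2,6-lutidine (2 equiv), CH2Cl2, −78 °C
Reagents that add atoms: triethylsilyl trifluoromethanesulfonate, CC[Si](CC)(CC)OS(=O)(=O)C(F)(F)F
Why: Silylation of a secondary alcohol with a silyl triflate and a hindered pyridine base. At −78 °C this should be faster than retro-aldol cleavage, C5 epimerisation or silyl enol ether formation; no stereocentre is touched.

Step 5
Reactants: 10 (2S,3R)-3-allyl-3-methyl-2-[(1S)-3-methyl-1-(triethylsilyloxy)but-3-en-1-yl]cyclopentan-1-one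
Product: 11 (3aR,8S,8aS)-3a,6-dimethyl-8-(triethylsilyloxy)-3,3a,4,7,8,8a-hexahydroazulen-1(2H)-one (text numbering: C4 ketone, C6 OSiEt3, C8=C9, trans ring fusion)
Conditions: second-generation Grubbs catalyst RuCl2(=CHPh)(PCy3)(H2IMes) (5 mol %), CH2Cl2 (0.005 M), 40 °C
Reagents that add atoms: none
Why: Ring-closing olefin metathesis between the monosubstituted allyl alkene (initiation site) and the 1,1-disubstituted alkene, driven by loss of ethene at high dilution, forming the trisubstituted C8=C9 cycloheptene. The arms are trans on the cyclopentanone, so the bicycle is trans-fused; no stereocentre is formed or touched under these neutral conditions.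

Step 6
Reactants: 11 (3aR,8S,8aS)-3a,6-dimethyl-8-(triethylsilyloxy)-3,3a,4,7,8,8a-hexahydroazulen-1(2H)-one
Product: 12 (3R,3aS,4S,8aR)-6,8a-dimethyl-3-(propan-2-yl)-4-(triethylsilyloxy)-1,2,3,3a,4,5,8,8a-octahydroazulen-3-ol
Conditions: i-PrMgCl (3 equiv), anhydrous CeCl3 (3 equiv), THF, −78 to 0 °C; aq. NH4Cl
Reagents that add atoms: isopropylmagnesium chloride, CC(C)[Mg]Cl
Why: Organocerium 1,2-addition to a hindered, enolisable ketone; the cerium reagent is weakly basic, which should suppress enolisation at C3/C5 and β-hydride reduction. The isopropyl group should enter from the H5 face, anti to the axial C1 methyl that sits 1,3 to the carbonyl on the other face, giving C4 (R) with the hydroxyl on the methyl face.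

Step 7
Reactants: 12 (3R,3aS,4S,8aR)-6,8a-dimethyl-3-(propan-2-yl)-4-(triethylsilyloxy)-1,2,3,3a,4,5,8,8a-octahydroazulen-3-ol
Product: 13 (3R,3aS,4S,8aR)-6,8a-dimethyl-3-(propan-2-yl)-1,2,3,3a,4,5,8,8a-octahydroazulene-3,4-diol (jaeschkeanadiol)
Conditions: Bu4NF (1.5 equiv), THF, 0 °C to rt
Reagents that add atoms: none
Why: Fluoride-induced cleavage of a triethylsilyl ether; the tertiary alcohol and the alkene are inert. Should the silyl group have migrated to the C4 oxygen in step 6, it is removed all the same.

Step 8
Reactants: 13 jaeschkeanadiol
Product: 14 epoxy diol, the 8,9-epoxide of 13 with the oxygen on the H5 face (text numbering: 1R,4R,5S,6S,8R,9S)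
Conditions: VO(acac)2 (5 mol %), t-BuOOH (1.5 equiv, in decane), CH2Cl2, 0 °C to rt
Reagents that add atoms: tert-butyl hydroperoxide, CC(C)(C)OO
Why: Hydroxyl-directed vanadium-catalysed epoxidation of a homoallylic alcohol: the C6 alkoxide holds the vanadium peroxide over the H5 face of C8=C9 and sets C8 (R) and C9 (S). The same face is the sterically open one, since the axial C1 methyl shields the other, so direction and substrate bias should agree. The epoxy alcohol is syn and cannot open itself by backside attack.

Step 9
Reactants: 14 epoxy diol; 15 3,4-dimethoxybenzoyl chloride
Product: 16 target CNP0251065.1, the C6 3,4-dimethoxybenzoate of 14 (text numbering: 1R,4R,5S,6S,8R,9S)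
Conditions: 15 (1.5 equiv), Et3N (3 equiv), DMAP (0.2 equiv), CH2Cl2, 0 °C to rt
Reagents that add atoms: none
Why: DMAP-catalysed acylation of the secondary C6 hydroxyl with an acid chloride. The tertiary C4 hydroxyl, flanked by isopropyl and the ring fusion, should not react, and the basic medium should leave the epoxide intact.

## Compound list

1 | 3-ethoxycyclopent-2-en-1-one | CCOC1=CC(=O)CC1 | starting material
2 | allylmagnesium bromide | C=CC[Mg]Br | starting material
3 | bromomagnesium 1-allyl-3-ethoxycyclopent-2-en-1-olate (racemic) | C=CCC1(O[Mg]Br)C=C(OCC)CC1 | intermediate
4 | 3-allylcyclopent-2-en-1-one | C=CCC1=CC(=O)CC1 | intermediate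
5 | 3-methylbut-3-en-1-ol | CC(=C)CCO | starting material
6 | 3-methylbut-3-enal | CC(=C)CC=O | intermediate
7 | trimethylaluminium | C[Al](C)C | starting material
8 | dimethylaluminium (3R)-3-allyl-3-methylcyclopent-1-en-1-olate | C=CC[C@@]1(C)CCC(O[Al](C)C)=C1 | intermediate
9 | (2S,3R)-3-allyl-2-[(1S)-1-hydroxy-3-methylbut-3-en-1-yl]-3-methylcyclopentan-1-one | C=CC[C@@]1(C)CCC(=O)[C@@H]1[C@@H](O)CC(C)=C | intermediate
10 | (2S,3R)-3-allyl-3-methyl-2-[(1S)-3-methyl-1-(triethylsilyloxy)but-3-en-1-yl]cyclopentan-1-one | C=CC[C@@]1(C)CCC(=O)[C@@H]1[C@@H](O[Si](CC)(CC)CC)CC(C)=C | intermediate
11 | (3aR,8S,8aS)-3a,6-dimethyl-8-(triethylsilyloxy)-3,3a,4,7,8,8a-hexahydroazulen-1(2H)-one | CC[Si](CC)(CC)O[C@H]1CC(C)=CC[C@@]2(C)CCC(=O)[C@H]12 | intermediate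
12 | (3R,3aS,4S,8aR)-6,8a-dimethyl-3-(propan-2-yl)-4-(triethylsilyloxy)-1,2,3,3a,4,5,8,8a-octahydroazulen-3-ol | CC[Si](CC)(CC)O[C@H]1CC(C)=CC[C@@]2(C)CC[C@@](O)(C(C)C)[C@H]12 | intermediate
13 | (3R,3aS,4S,8aR)-6,8a-dimethyl-3-(propan-2-yl)-1,2,3,3a,4,5,8,8a-octahydroazulene-3,4-diol (jaeschkeanadiol) | O[C@H]1CC(C)=CC[C@@]2(C)CC[C@@](O)(C(C)C)[C@H]12 | intermediate
14 | 8,9-epoxide of 13, oxygen on the H5 face (text numbering 1R,4R,5S,6S,8R,9S) | O[C@H]1C[C@@]2(C)O[C@H]2C[C@@]2(C)CC[C@@](O)(C(C)C)[C@H]12 | intermediate
15 | 3,4-dimethoxybenzoyl chloride | COc1ccc(C(=O)Cl)cc1OC | starting material
16 | CNP0251065.1, C6 3,4-dimethoxybenzoate of 14 (text numbering 1R,4R,5S,6S,8R,9S) | COc1ccc(C(=O)O[C@H]2C[C@@]3(C)O[C@H]3C[C@@]3(C)CC[C@@](O)(C(C)C)[C@H]23)cc1OC | target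

## Step count and risks

Total: 9 steps. Longest linear sequence: 8 steps (1, 3, 4, 5, 6, 7, 8, 9, from 3-ethoxycyclopent-2-en-1-one); step 2 is a one-step side branch.

**Step 3 (key step).** The most likely failure is poor facial discrimination at C5, because the enolate faces differ only by methyl against a CH2 arm. Second is loss of the labile aldehyde (methylation by residual Me3Al, or isomerisation to the conjugated enal) before the hindered enolate reaches it. Fallback: setting out from 4, the copper-catalysed methyl addition is run alone and enolate 8 is silylated in the flask with Me3SiOTf to give the trimethylsilyl enol ether F1, which is isolated and freed of aluminium and copper residues. MeLi in THF then converts it into the lithium enolate F2, which adds to 6 at −78 °C through a lithium-centred chair and returns to the route at 9. Separating the two bond formations removes the competition between Me3Al and the enolate for the aldehyde and allows the enolate counter-ion to be chosen for tighter facial control.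

**Step 5.** Ring closure may lose to intermolecular metathesis at the allyl terminus, or to ruthenium-hydride migration of the allyl double bond, because the second alkene is 1,1-disubstituted and initiates slowly. Fallback: setting out from 10, the order is changed. i-PrMgCl/CeCl3 adds to the monocyclic ketone first (attack anti to the C5 side chain) to give the monocyclic carbinol F3. Its tetrahedral C4 with the isopropyl group pushes the C5 side chain toward the allyl arm, and it has no epimerisable ketone. Metathesis of F3 with the same ruthenium catalyst returns to the route at 12.

**Step 6.** Enolisation or β-hydride reduction may take the place of addition at the crowded C4 carbonyl, or the nucleophile may attack in part from the methyl face. Fallback: setting out from 11, the smaller sp2 nucleophile isopropenylmagnesium bromide with CeCl3 gives the isopropenyl carbinol F4. Hydrogenation over RhCl(PPh3)3, which reduces a 1,1-disubstituted alkene much faster than the trisubstituted ring alkene, returns to the route at 12.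

**Step 8.** The C6 hydroxyl is equatorial and may fail to hold the vanadium over the alkene, which would mean loss of direction. Alternatively the Lewis-acidic metal may trigger transannular opening of the new epoxide by the C4 hydroxyl. Fallback: setting out from 13, the order of the last two steps is reversed. Acylation with 15 (Et3N, DMAP) gives jaeschkeanadiol 3,4-dimethoxybenzoate F5. Epoxidation with mCPBA buffered by NaHCO3 then relies only on the shielding of the methyl face by the axial C1 methyl and arrives directly at 16.

## Further compounds

F1 | step 3 | trimethylsilyl enol ether, (3R)-3-allyl-3-methyl-1-(trimethylsilyloxy)cyclopent-1-ene | C=CC[C@@]1(C)CCC(O[Si](C)(C)C)=C1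
F2 | step 3 | lithium (3R)-3-allyl-3-methylcyclopent-1-en-1-olate | C=CC[C@@]1(C)CCC(O[Li])=C1
F3 | step 5 | monocyclic carbinol, isopropyl adduct of 10 at C4 | C=CC[C@@]1(C)CC[C@@](O)(C(C)C)[C@@H]1[C@@H](O[Si](CC)(CC)CC)CC(C)=C
F4 | step 6 | isopropenyl carbinol, isopropenyl analogue of 12 | CC[Si](CC)(CC)O[C@H]1CC(C)=CC[C@@]2(C)CC[C@@](O)(C(C)=C)[C@H]12
F5 | step 8 | jaeschkeanadiol 6-O-(3,4-dimethoxybenzoate) | COc1ccc(C(=O)O[C@H]2CC(C)=CC[C@@]3(C)CC[C@@](O)(C(C)C)[C@H]23)cc1OC
A1 | alternative 1 | monocyclic neopentyl iodide/(Z)-vinyl iodide bis-silyl ether | IC[C@@]1(C)CC[C@@](O[Si](C)(C)C)(C(C)C)[C@@H]1[C@@H](O[Si](CC)(CC)CC)C/C(C)=C\I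
A2 | alternative 1 | bis-silyl ether of the bicyclic 8,9-ene diol | CC[Si](CC)(CC)O[C@H]1CC(C)=CC[C@@]2(C)CC[C@@](O[Si](C)(C)C)(C(C)C)[C@H]12
A3 | alternative 2 | 2-[1-(tert-butyldimethylsilyloxy)-3-methoxy-3-methylpent-4-enyl]-3-methylcyclopent-2-en-1-one | O=C1CCC(C)=C1[C@@H](O[Si](C)(C)C(C)(C)C)C[C@@](C)(OC)C=C
A4 | alternative 2 | tricyclic photoadduct (cyclopentanone, cyclobutane, cyclopentane) | O=C1CC[C@]2(C)C[C@H]3[C@](C)(OC)C[C@H](O[Si](C)(C)C(C)(C)C)[C@@]123
A5 | alternative 3 | divinyl aldehyde with silyloxy ketal side chain | O=C[C@H]([C@@H](O[Si](CC)(CC)CC)CC1(C)OCCO1)C(C)(C=C)C=C
A6 | alternative 3 | 3-methyl-3-vinylcyclopentanone with silyloxy ketal side chain at C2 | C=C[C@@]1(C)CCC(=O)[C@@H]1[C@@H](O[Si](CC)(CC)CC)CC1(C)OCCO1
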